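Ochre at 30 mol% catalyst stood at 64% after 10.0 h, more than amber at 13 mol% with 41%. I had to decide how the next flask should take its coupling partner.

| flask | substrate | coupling partner | free catalyst | remark | time |
|---|---|---|---|---|---|
| green | 0.50 M | 0.90 equiv | 20 mol% | run made earlier |  |
| amber | 0.50 M | 0.90 equiv | 13 mol% | run made earlier |  |
| ochre | 0.50 M | 0.90 equiv | 30 mol% | run made earlier |  |
| west | 0.50 M | 0.900 equiv (fed, over 6.0 h) | 20 mol% | all else is in the flask from the start; the feed brings no volume worth counting | 8.0 h |
| north-east | 0.50 M (fed, over 6.0 h) | 0.900 equiv | 20 mol% | all else is in the flask from the start; the feed brings no volume worth counting | 8.0 h |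
| south | 0.50 M | 0.900 equiv | 20 mol% | everything together at the start | 8.0 h |
| south-west | 0.50 M | 0.900 equiv (fed, over 1.5 h) | 20 mol% | all else is in the flask from the start; the feed brings no volume worth counting | 8.0 h |
| south-east | 0.50 M (in portions, 5, over 6.0 h) | 0.900 equiv | 20 mol% | first portion at the start, last at 6.0 h | 8.0 h |

| green: time / h | green: target / % | amber: time / h | amber: target / % | ochre: time / h | ochre: target / % |
|---|---|---|---|---|---|
| 0.333 | 8 | 0.667 | 8 | 1.50 | 39 |
| 1.00 | 20 | 2.00 | 23 | 3.00 | 50 |
| 1.50 | 27 | 3.00 | 27 | 5.00 | 56 |
| 2.50 | 36 | 5.00 | 35 | 6.00 | 58 |
| 4.00 | 42 | 8.00 | 39 | 8.00 | 61 |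
| 5.00 | 44 | 10.0 | 41 | 10.0 | 64 |

(each reading ± 1.5 percentage points)

- what may be going on: substrate + free catalyst <-> free catalyst + open intermediate; free catalyst + open intermediate <-> catalyst intermediate; coupling partner + catalyst intermediate -> free catalyst + target; substrate + coupling partner -> uncatalysed product

1. the flask with the highest amount of target, in percent of the substrate charged ("all alike" if they lie within 1.5 percentage points) (west / north-east / south / south-west / south-east / all alike)
2. final target, as a percentage of the substrate charged, in west
3. final target, as a percentage of the substrate charged, in north-east
4. final target, as a percentage of the substrate charged, in south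
5. final target, as a percentage of the substrate charged, in south-west
6. final target, as a percentage of the substrate charged, in south-east

I assumed that the steps to the catalyst intermediate stood at equilibrium. Target then forms in proportion to free catalyst, substrate and partner, and uncatalysed product forms in proportion to substrate and partner. I called the quotient, target made per uncatalysed product made, the branch ratio (a selectivity factor). It scales with free catalyst, and substrate and partner cancel from it.

Partner that reacts ends in one of the two products. I treated ochre's last reading as nearly finished, although it was still rising. That gave 26.0% of the substrate charge as uncatalysed product. Scaled to 20 mol% catalyst, that reading gave me a branch ratio of about 1.64. A finished batch at that ratio holds about 55.9% target.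

But no open intermediate stands in a fresh flask, so partner charged at the start meets substrate that has not opened. I therefore wanted partner held back, though not for long. West leaves 2.00 h after its feed, less than the 2.50 h green took to reach 36%. South-west leaves 6.50 h. I chose south-west. The forecast chose west, holding that feeding partner keeps its level low, “which suppresses the background”, its word for the step to uncatalysed product.

The flasks gave south-west as the best:

| Flask | Forecast | Result |
|---|---|---|
| west | 65% | 54.5% |
| north-east | 46% | 47.0% |
| south | 48% | 51.3% |
| south-west | 53% | 56.9% |
| south-east | 46% | 46.2% |

    substrate + free catalyst ⇌ free catalyst + open intermediate (K = 0.670, k = 0.00292 M⁻¹ s⁻¹)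
    free catalyst + open intermediate ⇌ catalyst intermediate (K = 1.10 M⁻¹, k = 0.321 M⁻¹ s⁻¹)
    coupling partner + catalyst intermediate → free catalyst + target (k = 0.0115 M⁻¹ s⁻¹)
    substrate + coupling partner → uncatalysed product (k = 2.46 × 10⁻⁴ M⁻¹ s⁻¹)

Against my 1.64, target over uncatalysed product at 8.00 h stood at 1.61 in south, 2.24 in south-west and 2.63 in west. West had the better ratio, but at 8.00 h it still held 16.4% of its partner, against 8.50% in south-west.

Take south-east at 0.30 M substrate with the same loading. Its catalyst per volume falls with the substrate, so I reckon a branch ratio of 0.985. That flask gave 31.4% target and 28.4% uncatalysed product, a ratio of 1.11.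

Readings and results were computed on assumed constants; noise was put on by code.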